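## Retrosynthetic overview

1. Target oxolane ⇒ (both C–O bonds, last step) unprotected erythro-2,3-dimethyl-1,4-diarylbutane-1,4-diol, the hydrate of the bis(para-quinone methide) that 8–8′ coupling gives in nature. Closure through the hydroxy quinone methide is stereoconvergent and sets both benzylic centres.
2. Diol ⇒ (C–aryl bond) ring A/ring C aryllithium + γ-(ring B)-α,β-dimethylbutyrolactone, then reduction.
3. Lactone ⇒ keto acid ⇒ Rh-catalysed enantioselective arylative opening of meso cis-2,3-dimethylsuccinic anhydride, which fixes the two methyl-bearing centres and tells the two ends apart.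
4. Ring A/ring C fragment ⇒ Ir-catalysed asymmetric hydrogenation of an (E)-1,2-diarylpropene ⇒ Heck coupling of 4-bromo-2-iodoanisole with trans-anethole.
5. Rings: a lactone is made in step 3 only as an acyl donor and is opened again in step 8; the oxolane, the one ring of the target built here, is closed last (step 9).

Abbreviations: TIPS = tri(propan-2-yl)silyl; tBu-PHOX = 4-tert-butyl-2-[2-(diphenylphosphanyl)phenyl]-4,5-dihydro-1,3-oxazole; cod = cycloocta-1,5-diene. Ring A = aryl on C2 of the oxolane (carries the side chain), ring B = 4-hydroxyphenyl on C5, ring C = 4-hydroxyphenyl of the side chain.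

Assumption: the ligand enantiomers named in steps 2 and 5 are taken, by analogy with the parent substrates, to give the drawn configurations (the antipodal ligands are equally available); centres drawn without configuration (C4 of 7, C5 of 8, C2/C5 of 16, C1/C4 of 17 and 18, C4 of 19) are epimer mixtures that converge in step 9.

## Route

Step 1
Reactants: 1 meso-2,3-dimethylsuccinic acid [(2R,3S)-2,3-dimethylbutanedioic acid]
Product: 2 cis-2,3-dimethylsuccinic anhydride [(3R,4S)-3,4-dimethyloxolane-2,5-dione]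
Conditions: AcCl (neat), reflux, 2 h; evaporate
Reagents that add atoms: none
Why: Cyclodehydration of a 1,4-diacid with acetyl chloride gives the five-membered anhydride, and because the meso acid is used and neither α-centre is touched the two methyl groups end up cis.

Step 2
Reactants: 3 (4-bromophenoxy)tri(propan-2-yl)silane; 2 cis-2,3-dimethylsuccinic anhydride
Product: 6 (2R,3S)-2,3-dimethyl-4-oxo-4-(4-TIPSO-phenyl)butanoic acid, via aryllithium 4 (not isolated), via arylzinc triflate 5 (not isolated)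
Conditions: 3, n-BuLi, THF, −78 °C; Zn(OTf)2, −78 °C to rt; then 2, [Rh(cod)Cl]2 (4 mol%), (S)-tBu-PHOX (8 mol%), THF, 50 °C; 1 M HCl
Reagents that add atoms: none
Why: Rhodium-catalysed enantioselective desymmetrisation of a meso cyclic anhydride by an arylzinc reagent (a Negishi-type acyl cross-coupling) lets the chiral phosphinooxazoline complex insert into one of the two enantiotopic acyl–oxygen bonds, so the two pre-existing cis methyl stereocentres are differentiated and fixed as (2R,3S) in this single step.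

Step 3
Reactants: 6 (2R,3S)-2,3-dimethyl-4-oxo-4-(4-TIPSO-phenyl)butanoic acid
Product: 8 (3R,4S)-3,4-dimethyl-5-(4-TIPSO-phenyl)oxolan-2-one (C5 epimers), via hydroxy acid 7 (not isolated)
Conditions: NaBH4, EtOH, 0 °C to rt; then 1 M HCl (pH 2), rt
Reagents that add atoms: none
Why: Borohydride reduction of the aryl ketone followed by acid-induced lactonisation of the γ-hydroxy acid gives the butyrolactone without touching C3 and C4, and the configuration of the new benzylic centre C5 does not matter because it is set again through a quinone methide in step 9.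

Step 4
Reactants: 9 4-bromo-2-iodo-1-methoxybenzene; 10 trans-anethole [1-methoxy-4-[(E)-prop-1-enyl]benzene]
Product: 11 4-bromo-1-methoxy-2-[(E)-1-(4-methoxyphenyl)prop-1-en-2-yl]benzene
Conditions: Pd(OAc)2 (5 mol%), n-Bu4NCl, NaHCO3, DMF, 80 °C; crystallise the (E)-isomer
Reagents that add atoms: none
Why: Mizoroki–Heck arylation under ligand-free phase-transfer conditions reacts at the C–I bond only, the aryl group adds to the methyl-bearing alkene carbon so that palladium sits at the benzylic position, and syn insertion into the (E)-alkene followed by syn β-hydride elimination gives the (E)-1,2-diarylpropene.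

Step 5
Reactants: 11 4-bromo-1-methoxy-2-[(E)-1-(4-methoxyphenyl)prop-1-en-2-yl]benzene
Product: 12 4-bromo-1-methoxy-2-[(2R)-1-(4-methoxyphenyl)propan-2-yl]benzene
Conditions: H2 (50 bar), [Ir(cod)((S)-tBu-PHOX)][B(C6H3-3,5-(CF3)2)4] (1 mol%), CH2Cl2, rt
Reagents that add atoms: none
Why: Iridium-catalysed asymmetric hydrogenation of an unfunctionalised trisubstituted (E)-1,2-diarylpropene with a cationic phosphinooxazoline complex adds hydrogen to one enantioface under catalyst control and sets the (R)-configured benzylic methyl stereocentre while leaving the aryl bromide untouched.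

Step 6
Reactants: 12 4-bromo-1-methoxy-2-[(2R)-1-(4-methoxyphenyl)propan-2-yl]benzene
Product: 13 4-bromo-2-[(2R)-1-(4-hydroxyphenyl)propan-2-yl]phenol
Conditions: BBr3 (3 equiv), CH2Cl2, −78 °C to rt; then H2O
Reagents that add atoms: none
Why: Lewis-acid O-demethylation of both aryl methyl ethers with BBr3 is done here on a robust saturated fragment that has no acid-labile benzylic ether, and the benzylic stereocentre is not affected.

Step 7
Reactants: 13 4-bromo-2-[(2R)-1-(4-hydroxyphenyl)propan-2-yl]phenol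
Product: 14 4-bromo-1-TIPSO-2-[(2R)-1-(4-TIPSO-phenyl)propan-2-yl]benzene
Conditions: TIPSOTf (2.4 equiv), 2,6-lutidine, CH2Cl2, 0 °C to rt
Reagents that add atoms: tri(propan-2-yl)silyl trifluoromethanesulfonate (TIPSOTf), CC(C)[Si](OS(=O)(=O)C(F)(F)F)(C(C)C)C(C)C
Why: Silylation of both phenols gives triisopropylsilyl ethers that survive the organolithium and borohydride steps and later leave with fluoride under conditions that spare a para-hydroxybenzylic ether.

Step 8
Reactants: 14 4-bromo-1-TIPSO-2-[(2R)-1-(4-TIPSO-phenyl)propan-2-yl]benzene; 8 (3R,4S)-3,4-dimethyl-5-(4-TIPSO-phenyl)oxolan-2-one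
Product: 17 (2R,3S)-2,3-dimethyl-1-{4-TIPSO-3-[(2R)-1-(4-TIPSO-phenyl)propan-2-yl]phenyl}-4-(4-TIPSO-phenyl)butane-1,4-diol (C1/C4 epimers), via aryllithium 15 (not isolated), via lactol 16 (not isolated)
Conditions: 14, t-BuLi (2 equiv), THF, −78 °C; add 8, −78 °C; then MeOH, NaBH4, −78 to 0 °C; H2O
Reagents that add atoms: none
Why: Bromine–lithium exchange gives an aryllithium that adds once to the lactone carbonyl at −78 °C because the lithium hemiketal does not collapse until it is quenched, and in situ borohydride reduction of the lactol (hydroxy ketone) then gives the 1,4-diol as a mixture of C1/C4 epimers with the C2, C3 and side-chain stereocentres untouched.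

Step 9
Reactants: 17 (2R,3S)-2,3-dimethyl-1-{4-TIPSO-3-[(2R)-1-(4-TIPSO-phenyl)propan-2-yl]phenyl}-4-(4-TIPSO-phenyl)butane-1,4-diol
Product: 20 4-[(2S,3S,4R,5R)-5-{4-hydroxy-3-[(2R)-1-(4-hydroxyphenyl)propan-2-yl]phenyl}-3,4-dimethyloxolan-2-yl]phenol, via triphenol diol 18 (not isolated), via hydroxy quinone methide 19 (not isolated)
Conditions: TBAF (3.3 equiv), AcOH (3.3 equiv), THF, 0 °C to rt; then 1 M aq HCl, THF/H2O (0.01 M), rt to 45 °C until the isomer ratio is constant
Reagents that add atoms: none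
Why: Fluoride desilylation unmasks the three phenols and dilute acid then ionises the para-hydroxybenzylic alcohols to the hydroxy para-quinone methide that the biosynthesis reaches after 8–8′ coupling and hydration, whose intramolecular oxa-Michael (7-O-7′) closure is reversible, so that all four diol epimers converge under thermodynamic control on the oxolane with each aryl group trans to its neighbouring methyl group (the two benzylic centres are set here, the two methyl-bearing centres come from step 2 and the side-chain centre from step 5).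

## Compound list

1 | meso-2,3-dimethylsuccinic acid, (2R,3S)-2,3-dimethylbutanedioic acid | C[C@@H](C(=O)O)[C@H](C)C(=O)O | starting material
2 | cis-2,3-dimethylsuccinic anhydride, (3R,4S)-3,4-dimethyloxolane-2,5-dione | C[C@@H](C1=O)[C@H](C)C(=O)O1 | intermediate
3 | (4-bromophenoxy)tri(propan-2-yl)silane | CC(C)[Si](Oc1ccc(Br)cc1)(C(C)C)C(C)C | starting material
4 | (4-TIPSO-phenyl)lithium | [Li]c1ccc(O[Si](C(C)C)(C(C)C)C(C)C)cc1 | intermediate (not isolated)
5 | (4-TIPSO-phenyl)zinc trifluoromethanesulfonate | FC(F)(F)S(=O)(=O)O[Zn]c1ccc(O[Si](C(C)C)(C(C)C)C(C)C)cc1 | intermediate (not isolated)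
6 | (2R,3S)-2,3-dimethyl-4-oxo-4-(4-TIPSO-phenyl)butanoic acid | C[C@@H](C(=O)O)[C@H](C)C(=O)c1ccc(O[Si](C(C)C)(C(C)C)C(C)C)cc1 | intermediate
7 | (2R,3S)-4-hydroxy-2,3-dimethyl-4-(4-TIPSO-phenyl)butanoic acid, C4 epimers | C[C@@H](C(=O)O)[C@H](C)C(O)c1ccc(O[Si](C(C)C)(C(C)C)C(C)C)cc1 | intermediate (not isolated)
8 | (3R,4S)-3,4-dimethyl-5-(4-TIPSO-phenyl)oxolan-2-one, C5 epimers | C[C@@H](C1=O)[C@H](C)C(c2ccc(O[Si](C(C)C)(C(C)C)C(C)C)cc2)O1 | intermediate
9 | 4-bromo-2-iodo-1-methoxybenzene | COc1ccc(Br)cc1I | starting material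
10 | trans-anethole, 1-methoxy-4-[(E)-prop-1-enyl]benzene | COc1ccc(/C=C/C)cc1 | starting material
11 | 4-bromo-1-methoxy-2-[(E)-1-(4-methoxyphenyl)prop-1-en-2-yl]benzene | C/C(=C\c1ccc(OC)cc1)c1cc(Br)ccc1OC | intermediate
12 | 4-bromo-1-methoxy-2-[(2R)-1-(4-methoxyphenyl)propan-2-yl]benzene | COc1ccc(Br)cc1[C@H](C)Cc1ccc(OC)cc1 | intermediate
13 | 4-bromo-2-[(2R)-1-(4-hydroxyphenyl)propan-2-yl]phenol | Oc1ccc(Br)cc1[C@H](C)Cc1ccc(O)cc1 | intermediate
14 | 4-bromo-1-TIPSO-2-[(2R)-1-(4-TIPSO-phenyl)propan-2-yl]benzene | CC(C)[Si](Oc1ccc(Br)cc1[C@H](C)Cc1ccc(O[Si](C(C)C)(C(C)C)C(C)C)cc1)(C(C)C)C(C)C | intermediate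
15 | {4-TIPSO-3-[(2R)-1-(4-TIPSO-phenyl)propan-2-yl]phenyl}lithium | CC(C)[Si](Oc1ccc([Li])cc1[C@H](C)Cc1ccc(O[Si](C(C)C)(C(C)C)C(C)C)cc1)(C(C)C)C(C)C | intermediate (not isolated)
16 | (3R,4S)-3,4-dimethyl-2-{4-TIPSO-3-[(2R)-1-(4-TIPSO-phenyl)propan-2-yl]phenyl}-5-(4-TIPSO-phenyl)oxolan-2-ol, C2/C5 epimers | C[C@@H](C1(O)c2ccc(O[Si](C(C)C)(C(C)C)C(C)C)c([C@H](C)Cc3ccc(O[Si](C(C)C)(C(C)C)C(C)C)cc3)c2)[C@H](C)C(c2ccc(O[Si](C(C)C)(C(C)C)C(C)C)cc2)O1 | intermediate (not isolated)
17 | (2R,3S)-2,3-dimethyl-1-{4-TIPSO-3-[(2R)-1-(4-TIPSO-phenyl)propan-2-yl]phenyl}-4-(4-TIPSO-phenyl)butane-1,4-diol, C1/C4 epimers | C[C@@H](C(O)c1ccc(O[Si](C(C)C)(C(C)C)C(C)C)c([C@H](C)Cc2ccc(O[Si](C(C)C)(C(C)C)C(C)C)cc2)c1)[C@H](C)C(O)c1ccc(O[Si](C(C)C)(C(C)C)C(C)C)cc1 | intermediate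
18 | (2R,3S)-1-{4-hydroxy-3-[(2R)-1-(4-hydroxyphenyl)propan-2-yl]phenyl}-4-(4-hydroxyphenyl)-2,3-dimethylbutane-1,4-diol, C1/C4 epimers | C[C@@H](C(O)c1ccc(O)c([C@H](C)Cc2ccc(O)cc2)c1)[C@H](C)C(O)c1ccc(O)cc1 | intermediate (not isolated)
19 | hydroxy para-quinone methide formed from 18 by loss of water at the ring B carbinol (one of the two possible regioisomers; methyl-bearing and side-chain centres as in 18) | C[C@@H](C(O)c1ccc(O)c([C@H](C)Cc2ccc(O)cc2)c1)[C@H](C)C=C1C=CC(=O)C=C1 | intermediate (not isolated)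
20 | 4-[(2S,3S,4R,5R)-5-{4-hydroxy-3-[(2R)-1-(4-hydroxyphenyl)propan-2-yl]phenyl}-3,4-dimethyloxolan-2-yl]phenol (aryl/methyl trans, methyl/methyl cis, methyl/aryl trans) | C[C@@H]1[C@H](C)[C@@H](c2ccc(O)cc2)O[C@H]1c1ccc(O)c([C@H](C)Cc2ccc(O)cc2)c1 | target

## Step count and risks

Total steps: 9. Longest linear sequence: 6 steps (steps 4, 5, 6, 7, 8 and 9; the anhydride branch, steps 1, 2, 3, 8 and 9, is 5 steps).

The three steps most likely to fail are the desymmetrisation (step 2), the Heck coupling (step 4) and the final quinone methide cyclisation (step 9).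

The desymmetrisation of step 2 may give low enantioselectivity or conversion with this silyloxy-substituted arylzinc. The fallback sets out from 2 and comes back to the route at 8, and replaces the metal-catalysed arylative opening by an organocatalytic alcoholysis. Methanolysis of 2 mediated by quinine (MeOH, toluene, −55 °C; quinidine if the opposite sense is found) gives the hemiester (2S,3R)-4-methoxy-2,3-dimethyl-4-oxobutanoic acid F1. Oxalyl chloride with catalytic DMF converts it into methyl (2R,3S)-4-chloro-2,3-dimethyl-4-oxobutanoate F2. Acylation of arylzinc 5 with F2 under Pd(PPh3)4 catalysis gives methyl (2R,3S)-2,3-dimethyl-4-oxo-4-(4-TIPSO-phenyl)butanoate F3. NaBH4 reduction of F3 and acid-induced lactonisation with loss of methanol return to 8.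

The Heck coupling of step 4 may give regioisomeric 1,1-diarylpropenes, E/Z mixtures or reaction at the C–Br bond. The fallback sets out from 9 and comes back at 11, and builds the alkene by carbonyl olefination instead. Selective iodine–magnesium exchange of 9 (i-PrMgCl·LiCl, THF, −20 °C) and trapping with N-methoxy-N-methylacetamide give 1-(5-bromo-2-methoxyphenyl)ethan-1-one F4. Horner–Wadsworth–Emmons olefination of F4 with diethyl (4-methoxybenzyl)phosphonate (KOtBu, THF, 0 °C to reflux) and crystallisation of the (E)-isomer return to 11.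

The final cascade of step 9 may suffer from oligomerisation of the free quinone methide, incomplete equilibration of the benzylic centres, or loss of the methyl-bearing centres through tautomerisation to a vinylphenol. The fallback sets out from 17 and comes back at 20, and closes the ring before the phenols are unmasked. BF3·OEt2 (CH2Cl2, −40 °C) cyclises 17 through para-silyloxybenzyl cations to (2R,3R,4S,5S)-3,4-dimethyl-2-{4-TIPSO-3-[(2R)-1-(4-TIPSO-phenyl)propan-2-yl]phenyl}-5-(4-TIPSO-phenyl)oxolane F5, which can be purified and equilibrated as a stable ether. TBAF buffered with AcOH (THF, 0 °C) then removes the three silyl groups and gives 20.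

## Further compounds

F1 | step 2 | (2S,3R)-4-methoxy-2,3-dimethyl-4-oxobutanoic acid | C[C@@H](C(=O)OC)[C@H](C)C(=O)O
F2 | step 2 | methyl (2R,3S)-4-chloro-2,3-dimethyl-4-oxobutanoate | C[C@@H](C(=O)OC)[C@H](C)C(=O)Cl
F3 | step 2 | methyl (2R,3S)-2,3-dimethyl-4-oxo-4-(4-TIPSO-phenyl)butanoate | C[C@@H](C(=O)OC)[C@H](C)C(=O)c1ccc(O[Si](C(C)C)(C(C)C)C(C)C)cc1
F4 | step 4 | 1-(5-bromo-2-methoxyphenyl)ethan-1-one | CC(=O)c1cc(Br)ccc1OC
F5 | step 9 | (2R,3R,4S,5S)-3,4-dimethyl-2-{4-TIPSO-3-[(2R)-1-(4-TIPSO-phenyl)propan-2-yl]phenyl}-5-(4-TIPSO-phenyl)oxolane | C[C@@H]1[C@H](C)[C@@H](c2ccc(O[Si](C(C)C)(C(C)C)C(C)C)cc2)O[C@H]1c1ccc(O[Si](C(C)C)(C(C)C)C(C)C)c([C@H](C)Cc2ccc(O[Si](C(C)C)(C(C)C)C(C)C)cc2)c1
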